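The closed, stirred vessel holds substrate that turns to product under a held gas phase, with free catalyst, added ligand and impurity charged together. The two earlier runs differ from the new flask in catalyst loading and time.

the same everywhere: gas phase 110 mM (held); added ligand 360 mM; impurity 47 mM

| run | substrate | free catalyst | remark | time |
|---|---|---|---|---|
| birch | 3 M | 10 mol% | run made earlier |  |
| oak | 3 M | 16 mol% | run made earlier |  |
| flask | 3.0 M | 7.5 mol% |  | 20 h |

- birch (time / h: product / %): 1.33: 1.6; 2.50: 2.1; 5.00: 1.0; 8.00: 4.8; 15.0: 5.7
- oak (time / h: product / %): 1.33: 1.1; 2.50: 3.6; 5.00: 6.8; 8.00: 12.7; 15.0: 19.5

(each reading ± 1 percentage point)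

- at the start none of the gas is dissolved
- steps that have been proposed: gas phase <-> dissolved gas; substrate + dissolved gas + free catalyst -> free catalyst + product; free catalyst + added ligand <-> idle complex; free catalyst + impurity -> spent catalyst A; free catalyst -> spent catalyst B

- product at 20 h, in percent of the substrate charged
- the change that raises the amount of product at 20 h, in percent of the substrate charged most ("none" if none brings more than 2 percentage points) (north-east / south-east / north / none)
- amount of product at 20 h, in percent of the substrate charged, after north-east

- north-east: doubling the amount of free catalyst, all else as stated
- south-east: doubling the saturation concentration of gas phase, all else as stated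
- north: doubling the transfer coefficient of the gas phase, all else as stated

Counting turnovers, product per catalyst charged, gives the rate directly. The birch run made 0.0380 h⁻¹ on average over 15.0 h, its mean turnover frequency. At that time the oak reading stands 3.42 times the birch reading for 1.60 times the loading, so the ratio of their logarithms reads 2.62. This ratio, the steepness, is an apparent order in catalyst, more than the 1 of a catalyst working in proportion, and it carries the scatter of 1 percentage point on each reading.

The reckoning here lets turnovers per hour follow the loading to the power of the steepness less one. The flask's lower loading therefore multiplies the birch rate by 0.628, to 0.0239 h⁻¹. Held at that rate over the flask's 20 h, this gives 0.477 turnovers, fewer than one, or 3.58 % of the substrate. Doubling the loading multiplies that by 6.15, to 22.0 %, more than the factor 2 of doubled gas saturation in a step first order in dissolved gas, so this reckoning chooses north-east.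

The forecast, reading “a threshold from ligand binding”, gave 4 %, above this reckoning, chose north-east, and gave 20 % after it.

    gas phase ⇌ dissolved gas, rate k1*(csat - [dissolved gas]) (kL = 0.0140 min⁻¹)
    substrate + dissolved gas + free catalyst → free catalyst + product (k = 0.0720 L² mol⁻² min⁻¹)
    free catalyst + added ligand ⇌ idle complex, settled at all times (K = 220 L mol⁻¹)
    free catalyst + impurity → spent catalyst A (k = 4.10 L mol⁻¹ min⁻¹)
    free catalyst → spent catalyst B (k = 0.00120 min⁻¹)

The flask gives 3.43 %, or 0.457 turnovers. North-east adds 18 points, south-east 3.3 points and north 0.22 points. North-east reaches 21.4 %, a steepness of 2.64 across that doubling. A loading of 11 mol%, where the answer has moved 5 points, would part from the forecast's 4 %. The neighbouring flask has 1.8 M of substrate at the same loading, so its catalyst charge is 0.600 of the flask's. The steepness then gives 0.901 %. That neighbour gives 1.31 %, or 0.174 turnovers.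

(The readings were generated by integration from invented constants; noise was put on by code.)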